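All runs were computed with made-up constants, and the scatter is random.

- If a flask stops with D still in it, I ask first how deep it stops and only then how fast it gets there; here I put that to winter and noon, two runs that look nearly the same except that noon carried 4.00 times winter's X.

in all of them: D 0.20 M
- winter: Z 2 mM; X 0.50 mM; run made earlier
- noon: Z 2 mM; X 2 mM; run made earlier
- maple: Z 2.00 mM; X 1.0 mM; time 4.0 min
- alder: Z 2.00 mM; X 1.0 mM; time 10 min

| run | time / min | E / % | D / % |
|---|---|---|---|
| winter | 0.833 | 6.2 | 95.6 |
| winter | 1.50 | 5.5 | 94.9 |
| winter | 2.50 | 5.9 | 96.0 |
| winter | 3.00 | 7.5 | 93.4 |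
| noon | 0.417 | 9.0 | 90.9 |
| noon | 1.00 | 20.0 | 80.1 |
| noon | 2.00 | 25.9 | 74.3 |
| noon | 3.00 | 26.2 | 72.7 |

(standard deviation of a reading: 1 percentage point)

- which of these there is most of at the end, counted by the D in it, maple (E / D)
- which of these there is most of at the end, counted by the D in it, alder (E / D)
- the largest of these amounts at the end, in percent of the D charged, maple
- the largest of these amounts at the end, in percent of the D charged, alder

- Winter's four readings of D averaged 95.0% and showed no trend from 0.833 min onward.
- Noon's last two readings averaged 73.5%, and they differed by 1.6 percentage points against a scatter of 1 point per reading, so I took noon as stalled by 2.00 min.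
- Noon stopped with D to spare, at 73.5% of the charge, so D was not what ended either run; with D and Z charged alike, the two stalls differed with X.
- I called the stall depth the logarithm of charged D over D at the stall, which gave 0.0516 for winter and 0.308 for noon.
- The stall order, meaning the slope of ln(stall depth) against ln(X charge) at fixed D and Z, came to 1.29, as read from these readings.
- Maple and alder carry 2.00 times winter's X, which gave a depth of 0.126. I therefore expected D to lead in both at 88.2%, since 4.0 min and 10 min both lie beyond noon's stall.
- The forecast, a little below my figure, gave D for maple at 87% and D for alder at 87%: “The stall depends on X, not on D running out”.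
- The flask gave D at 87.7% in maple and D at 87.7% in alder, 0.50 points under my reckoning.

    D + X → J + E (k = 0.797 M⁻¹ s⁻¹)
    D + J → E + J, rate k2*[J]*[D] (k = 8.97 M⁻¹ s⁻¹)
    J + Z → L (k = 31.6 M⁻¹ s⁻¹)
    J → Q (k = 0.0198 s⁻¹)
    2 J ⇌ G, settled at all times (K = 1780 M⁻¹)

- In alder at 0.439 min, the half-life of J, the living end, by its passing with Z into L was 0.23 min, far shorter than the 10 min of the run, and X, the limiting reagent, ended at 0% of its charge. Alder's stall depth came to 0.131 against my 0.126, and D still stood at 87.7% after 100 min.
- For a neighbour of alder with 0.0040 M of X and its other charges and time as in alder, the stall order gave a depth of 0.752, so D at 47.1%. The computed flask has E ahead, with D lower than that at 38.3% and Z down to 3.7% of its charge.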